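**Retrosynthetic overview**
1. Target 17 ⇐ reduction of 5,8-endoperoxide 16 ⇐ singlet-oxygen [4+2] on ring-B diene acid 15 ⇐ dehydrogenation of tetracyclic acid 14.
2. 14 ⇐ thermal 6π closure, then intramolecular Diels–Alder, of trans-disubstituted cyclooctatriene 11 (cyclobutane and ring A first, then cyclopentane and ring B).
3. 11 ⇐ key step: cationic ring expansion of cycloheptatrienylcarbinyl acetate 7 to 8-octylhomotropylium 10, captured enantioselectively by the ε-carbon of sorbic acid trienolate 9.
4. 7 ⇐ ring contraction of cyclooctatetraene oxide 2 to aldehyde 5, trapped by octyl Grignard made from oct-1-ene; 2 ⇐ cyclooctatetraene 1; 9 ⇐ sorbic acid 8.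
5. Ring order: eight-membered ring → seven → eight → cyclobutane/ring A → cyclopentane/ring B.

The enantiomer of the IDPi acid that furnishes (1S,8S)-11 is the one used; the sense of induction is to be established on the first run.
Notation: core carbons C1–C13 are numbered in the order of the ring atoms in the target SMILES (C1 octyl-bearing, C5 tertiary carbinol, C6 carboxyl-bearing, C8 secondary carbinol, C10 CH2); ring A = C2,3,4,5,13,12; ring B = C5,6,7,8,9,13; β = the face of ring B that carries C10 and H13.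

**Step 1**
Reactants: 1 cycloocta-1,3,5,7-tetraene
Product: 2 cyclooctatetraene monoepoxide (9-oxabicyclo[6.1.0]nona-2,4,6-triene; cis; meso)
Conditions: mCPBA (1.0 equiv), CH2Cl2, 0 °C → rt
Reagents that add atoms: 3-chloroperoxybenzoic acid, OOC(=O)c1cccc(Cl)c1
Why: Prilezhaev epoxidation with one equivalent of peracid gives the known meso monoepoxide, so no stereocentre has to be controlled.

**Step 2**
Reactants: 3 oct-1-ene; 2 cyclooctatetraene monoepoxide
Product: 7 1-(cyclohepta-2,4,6-trien-1-yl)nonyl acetate (racemic), via octylmagnesium bromide 4 (not isolated), via cyclohepta-2,4,6-triene-1-carbaldehyde 5 (not isolated), via bromomagnesium alkoxide 6 (not isolated)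
Conditions: 3 (1.2 equiv), i-BuMgBr (1.1 equiv), Cp2TiCl2 (3 mol %), Et2O, rt, 6 h; then 2 (1.0 equiv), MgBr2·OEt2 (0.3 equiv), −20 °C → rt; then Ac2O (2 equiv), 0 °C → rt
Reagents that add atoms: acetic anhydride, CC(=O)OC(C)=O
Why: Titanocene-catalysed hydromagnesiation gives the primary Grignard, the magnesium Lewis acid induces the known Meinwald-type ring contraction (1,2-vinyl shift) of 2 to aldehyde 5, Grignard 1,2-addition and O-acetylation follow, and the racemic carbinol centre is erased in step 4.

**Step 3**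
Reactants: 8 sorbic acid
Product: 9 (3E)-1,1-bis(trimethylsilyloxy)hexa-1,3,5-triene
Conditions: LiN(iPr)2 (2.2 equiv), THF, −78 → 0 °C; Me3SiCl (2.4 equiv), −78 °C → rt; distil
Reagents that add atoms: chlorotrimethylsilane, C[Si](C)(C)Cl
Why: ε-Deprotonation of lithium sorbate gives the trienediolate, and O,O-disilylation gives the bis-silyl ketene acetal with the 3E alkene retained (silyl ketene acetal formation).

**Step 4**
Reactants: 7 1-(cyclohepta-2,4,6-trien-1-yl)nonyl acetate; 9 bis-silyl trienolate
Product: 14 tetracyclic 3,7-diene-6-carboxylic acid (1-octyl; H5 and CO2H β), via 8-octylhomotropylium 10 (not isolated), via cyclooctatriene silyl ester 11 (not isolated), via bicyclooctadiene silyl ester 12 (not isolated), via tetracyclic silyl ester 13 (not isolated)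
Conditions: 9 (1.5 equiv), IDPi Brønsted acid (imidodiphosphorimidate of two 3,3'-diaryl-BINOL units, N-triflyl; 3 mol %) as the enantiomer that leads to (1S,8S)-11, PhMe/CH2Cl2 4:1, −60 °C, 24 h; Et3N; then PhMe, 100 °C, 12 h; aq. citric acid
Reagents that add atoms: none
Why: Proposed new method: the silylated chiral acid ionises the acetate with participation of the adjacent ring C–C bond, a cationic 1,2-shift (Wagner–Meerwein/cyclopropylcarbinyl-type ring expansion, the closest known case being solvolytic cycloheptatrienylcarbinyl-to-homotropylium rearrangement) that gives achiral homoaromatic cation 10 paired with the chiral anion, which directs ε-attack of 9 to one of the two enantiotopic termini next to the octyl-bearing carbon and anti to the exo octyl group (sets C11 and trans-C1; closest known reactions are chiral-anion-directed bis-vinylogous Mukaiyama additions and chiral-anion control of non-classical carbocations), after which heating effects disrotatory 6π closure (C2, C12; only the closure that places the dienyl arm endo is productive and the other is reversible) and the tether-enforced exo intramolecular Diels–Alder reaction (C13, C9, C5, C6).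

**Step 5**
Reactants: 14 tetracyclic 3,7-diene-6-carboxylic acid
Product: 15 tetracyclic 3,5,7-triene-6-carboxylic acid
Conditions: Zn(TMP)2·2LiCl (2.2 equiv), THF, 0 °C → rt; [Pd(allyl)Cl]2 (2.5 mol %), allyl acetate (1.2 equiv), 60 °C; aq. HCl
Reagents that add atoms: none
Why: Allyl-palladium-catalysed α,β-dehydrogenation of the zinc enediolate gives the C5=C6 alkene by syn β-hydride elimination of the only sp3 β-hydrogen (H5, cis to palladium on the open β face), and the stereocentres at C1, C2, C9, C11, C12 and C13 are untouched.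

**Step 6**
Reactants: 15 tetracyclic 3,5,7-triene-6-carboxylic acid
Product: 17 target acid (5,8-dihydroxy; both OH β), via 5,8-endoperoxide 16 (not isolated)
Conditions: O2, tetraphenylporphyrin (1 mol %), white LED, CH2Cl2, −30 °C; then Zn dust, AcOH, 0 °C → rt
Reagents that add atoms: dioxygen, O=O
Why: Singlet-oxygen [4+2] cycloaddition to the only s-cis diene (C5=C6–C7=C8) from the β face, which is remote from ring A and the cyclobutane, sets C5 and C8 cis in one event, and O–O reduction with zinc gives the cis-1,4-diol with the C6=C7 enoic acid in place.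

**Compound list**
1 | cycloocta-1,3,5,7-tetraene | C1=CC=CC=CC=C1 | starting material
2 | cyclooctatetraene monoepoxide (cis, meso) | C1=CC=C[C@H]2O[C@H]2C=C1 | intermediate
3 | oct-1-ene | C=CCCCCCC | starting material
4 | octylmagnesium bromide | CCCCCCCC[Mg]Br | intermediate
5 | cyclohepta-2,4,6-triene-1-carbaldehyde | O=CC1C=CC=CC=C1 | intermediate
6 | bromomagnesium 1-(cyclohepta-2,4,6-trien-1-yl)nonan-1-olate (racemic) | CCCCCCCCC(O[Mg]Br)C1C=CC=CC=C1 | intermediate
7 | 1-(cyclohepta-2,4,6-trien-1-yl)nonyl acetate (racemic) | CCCCCCCCC(OC(C)=O)C1C=CC=CC=C1 | intermediate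
8 | sorbic acid, (2E,4E)-hexa-2,4-dienoic acid | C/C=C/C=C/C(=O)O | starting material
9 | (3E)-1,1-bis(trimethylsilyloxy)hexa-1,3,5-triene | C=C/C=C/C=C(O[Si](C)(C)C)O[Si](C)(C)C | intermediate
10 | 8-octylhomotropylium (8-octylcycloocta-2,4,6-trien-1-ylium, ion pair with the catalyst anion) | CCCCCCCCC1C=CC=CC=C[CH+]1 | intermediate
11 | trimethylsilyl (2E,4E)-6-[(1S,8S)-8-octylcycloocta-2,4,6-trien-1-yl]hexa-2,4-dienoate (trans) | CCCCCCCC[C@H]1/C=C\C=C/C=C\[C@@H]1C/C=C/C=C/C(=O)O[Si](C)(C)C | intermediate
12 | trimethylsilyl (2E,4E)-6-[(1S,6R,7R,8R)-8-octylbicyclo[4.2.0]octa-2,4-dien-7-yl]hexa-2,4-dienoate (7-endo arm, 8-exo octyl) | CCCCCCCC[C@H]1[C@@H]2C=CC=C[C@@H]2[C@@H]1C/C=C/C=C/C(=O)O[Si](C)(C)C | intermediate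
13 | trimethylsilyl ester of 14 | CCCCCCCC[C@H]1[C@@H]2C=C[C@@H]3[C@@H](C(=O)O[Si](C)(C)C)C=C[C@H]4C[C@H]1[C@H]2[C@@H]43 | intermediate
14 | tetracyclic 3,7-diene-6-carboxylic acid (1-octyl; ring B trans-fused to the cyclopentane, cis-fused to ring A; H5 and 6-CO2H β) | CCCCCCCC[C@H]1[C@@H]2C=C[C@@H]3[C@@H](C(=O)O)C=C[C@H]4C[C@H]1[C@H]2[C@@H]43 | intermediate
15 | tetracyclic 3,5,7-triene-6-carboxylic acid | CCCCCCCC[C@H]1[C@@H]2C=CC3=C(C(=O)O)C=C[C@H]4C[C@H]1[C@H]2[C@@H]43 | intermediate
16 | 5,8-epidioxy tetracyclic 3,6-diene-6-carboxylic acid (peroxide bridge β) | CCCCCCCC[C@H]1[C@@H]2C=C[C@]3(O5)C(C(=O)O)=C[C@@H](O5)[C@H]4C[C@H]1[C@H]2[C@@H]43 | intermediate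
17 | CNP0106718.3: 5,8-dihydroxy-1-octyl tetracyclic 3,6-diene-6-carboxylic acid (both OH β) | CCCCCCCC[C@H]1[C@@H]2C=C[C@]3(O)C(C(=O)O)=C[C@@H](O)[C@H]4C[C@H]1[C@H]2[C@@H]43 | target

**Step count**
Total steps: 6. Longest linear sequence: 5 (1 → 2 → 7 → 14 → 15 → 17).

**Steps most likely to fail**

Step 4 (the proposed new step). The carbinyl cation may undergo a 1,2-hydride shift to an alkyltropylium ion instead of ring expansion. The octyl group may end endo on 10, which would give the cis product. Enantiotopic-terminus selection by the chiral anion is untested. The fallback uses known chemistry, sets out from 2 and 3 and returns at 14. Hydroboration of 3 with Et2BH and boron–zinc exchange with Et2Zn give dioctylzinc F2. Cu(OTf)2/chiral binaphthol phosphoramidite-catalysed anti-SN2' desymmetrisation of 2 with F2 gives (1S,4S)-4-octylcycloocta-2,5,7-trien-1-ol F3. Hg(OAc)2-catalysed exchange with ethyl vinyl ether gives its vinyl ether F4. Claisen rearrangement of F4 (PhMe, 80 °C) delivers carbon to the ring on the face of the C–O bond, trans to octyl, and gives 2-[(1S,8S)-8-octylcycloocta-2,4,6-trien-1-yl]acetaldehyde F5. Horner–Wadsworth–Emmons reaction with triethyl 4-phosphonocrotonate and LiN(SiMe3)2 gives ethyl (2E,4E)-6-[(1S,8S)-8-octylcycloocta-2,4,6-trien-1-yl]hexa-2,4-dienoate F6. Heating F6 at 100 °C gives the tetracyclic ethyl ester F7 through the same 6π/Diels–Alder cascade, and LiOH hydrolysis gives 14.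

Step 5. β-Hydride elimination may go toward C9–H from a γ-bound palladium dienolate, or formation of the tetrasubstituted alkene may be slow. The fallback sets out from 14 and returns at 15. The dianion of 14 (LiN(iPr)2, 2.2 equiv) is sulfenylated with PhSSPh on the β face to give the 6-(phenylsulfanyl) acid F8. NaIO4 oxidation gives the sulfoxide F9. Thermolysis (PhMe, 110 °C, CaCO3) gives 15 by syn-elimination toward H5, the only β-hydrogen.

Step 2. Titanium residues may reduce or open the epoxide or couple the aldehyde, and leftover i-BuMgBr would add competitively. The fallback sets out from 3 and returns at 4. Radical anti-Markovnikov addition of HBr (dibenzoyl peroxide, hexane, 0 °C) gives 1-bromooctane F1. Magnesium turnings in Et2O convert F1 into titanium-free 4, which is then treated with 2 and Ac2O as in step 2 to give 7.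

**Further compounds**
F1 | step 2 | 1-bromooctane | CCCCCCCCBr
F2 | step 4 | dioctylzinc | CCCCCCCC[Zn]CCCCCCCC
F3 | step 4 | (1S,4S)-4-octylcycloocta-2,5,7-trien-1-ol (trans) | CCCCCCCC[C@H]1/C=C\C=C/[C@H](O)/C=C\1
F4 | step 4 | vinyl ether of F3 | CCCCCCCC[C@H]1/C=C\C=C/[C@H](OC=C)/C=C\1
F5 | step 4 | 2-[(1S,8S)-8-octylcycloocta-2,4,6-trien-1-yl]acetaldehyde | CCCCCCCC[C@H]1/C=C\C=C/C=C\[C@@H]1CC=O
F6 | step 4 | ethyl (2E,4E)-6-[(1S,8S)-8-octylcycloocta-2,4,6-trien-1-yl]hexa-2,4-dienoate | CCCCCCCC[C@H]1/C=C\C=C/C=C\[C@@H]1C/C=C/C=C/C(=O)OCC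
F7 | step 4 | ethyl ester of 14 | CCCCCCCC[C@H]1[C@@H]2C=C[C@@H]3[C@@H](C(=O)OCC)C=C[C@H]4C[C@H]1[C@H]2[C@@H]43
F8 | step 5 | 6-(phenylsulfanyl) derivative of 14 (SPh β) | CCCCCCCC[C@H]1[C@@H]2C=C[C@@H]3[C@@](C(=O)O)(Sc5ccccc5)C=C[C@H]4C[C@H]1[C@H]2[C@@H]43
F9 | step 5 | 6-(phenylsulfinyl) derivative of 14 | CCCCCCCC[C@H]1[C@@H]2C=C[C@@H]3[C@@](C(=O)O)(S(=O)c5ccccc5)C=C[C@H]4C[C@H]1[C@H]2[C@@H]43
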